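The earlier runs and the new flask are calculated from invented constants; the scatter is artificial.

common to all: starting complex 0.40 M
- elm: incoming ligand 0.25 M; run made earlier
- birch: incoming ligand 0.51 M; run made earlier
- maple: incoming ligand 0.85 M; run made earlier
- Saturday's: incoming ligand 0.320 M; time 3.0 h
- Sunday's: incoming ligand 0.400 M; time 3.0 h
- Friday's: incoming ligand 1.00 M; time 3.0 h

- elm (time / min: complex with one exchanged / %): 10.0: 9.9; 20.0: 17.2; 40.0: 27.1; 60.0: 33.2; 120: 42.2
- birch (time / min: complex with one exchanged / %): 12.0: 22.4; 30.0: 38.8; 60.0: 52.5; 90.0: 57.6; 120: 60.1
- maple (time / min: complex with one exchanged / %): 10.0: 28.6; 20.0: 44.0; 40.0: 57.1; 60.0: 61.0; 120: 58.0

(scatter of a reading: 0.3 percentage points)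

- what was read earlier has a scatter of 0.3 percentage points, one standard deviation
- candidate steps: starting complex + incoming ligand -> leaving ligand + complex with one exchanged; 2 incoming ligand -> homo dimer; complex with one exchanged + incoming ligand -> leaving ligand + complex with two exchanged

- which of these holds the largest part of the starting complex at the end of Saturday's (complex with one exchanged / starting complex / complex with two exchanged)
- which of these holds the largest part of the starting complex at the end of Sunday's (complex with one exchanged / starting complex / complex with two exchanged)
- which of these holds the largest part of the starting complex at the end of Friday's (complex with one exchanged / starting complex / complex with two exchanged)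
- amount of complex with one exchanged at the end of Friday's, in percent of the starting complex charged

1. The first exchange is the easy step: the earliest elm reading gives a rate constant of about 0.0396 /M/min, so each starting complex in Friday's begins at 2.38 /h.

2. Incoming ligand multiplies both exchanges, so the height of the peak of complex with one exchanged depends on one ratio: it equals that ratio raised to the power ratio over one minus ratio. An approximate solution for the maple peak reading of 61.0 % gives 0.265, the selectivity factor, the second step's rate constant over the first's.

3. Making over using of complex with one exchanged is therefore starting complex over complex with one exchanged, divided by this factor; ligand cancels, and the peak lies where the quotient passes one.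

4. Two things slow the first step. Its own falling substrate slows it, and ligand slows both steps: with the two products level, the two exchanges spend 0.600 M of ligand, leaving a factor of 0.400, and whatever goes to the homo dimer lowers that factor further.

5. Taking the square root of that factor as the mean slowing, Friday's lives through 4.51 first-step lifetimes, and fewer once the homo dimer's ligand is counted. The products draw level, with starting complex neglected, at 3.78, so this reckoning passes that point as long as the factor stays above 0.281, and on that condition it puts complex with two exchanged ahead on Friday's.

6. The forecast differs there: it names complex with one exchanged for Saturday's, complex with one exchanged for Sunday's, complex with one exchanged for Friday's, with 50 % on Friday's, holding that “one-exchanged stays narrowly ahead because dimerisation starves the second step”.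

    starting complex + incoming ligand → leaving ligand + complex with one exchanged (k = 2.80 /M/h)
    2 incoming ligand → homo dimer (k = 0.0730 /M/h)
    complex with one exchanged + incoming ligand → leaving ligand + complex with two exchanged (k = 0.760 /M/h)

At the end of Saturday's the largest part, 52.9 %, stands as complex with one exchanged, and at the end of Sunday's the largest part, 58.3 %, stands as complex with one exchanged. At the end of Friday's the largest part, 53.7 %, stands as complex with two exchanged, and the amount asked for is 44.4 %. In Friday's, complex with one exchanged is made 4.23 times faster than it is used at 0.279 h, but by 3.00 h making is slower than using, at 0.161 of it, and the carried factor gives 0.164 from the end amounts. The neighbour flask with 0.60 M of ligand gives 0.786 by the same rule at 3.00 h, and complex with one exchanged stands there at 61.0 %.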